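**Strategy.** Ring C (O1, C2, C3, C4, C4a, C8a) is disconnected into the three-atom phenol unit O1–C8a–C4a of ring A and the three-carbon unit C2–C3–C4 of an aryl vinyl ketone. In one flask a chiral Brønsted acid joins the free ortho carbon of a phloroglucinol-type phenol to the enone β-carbon (C4–C4a), the phenol oxygen closes onto the carbonyl (O1–C2), and the resulting 2-anisyl oxocarbenium ion is reduced enantioselectively by a Hantzsch ester to set C2. The step exploits the 1,3-C,O-dinucleophilic ring A and the cation-stabilising O1/anisyl pair at C2. The precursor is 3,5-dimethoxy-4-prenylphenol, made in two steps from 1,3-dimethoxybenzene.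

Key step: step 3

Remark: enone 7 is a catalogue compound that polymerises on storage; it is passed through a short pad of neutral Al2O3 immediately before use.

**Step 1**
Reactants: 1 1,3-dimethoxybenzene; 2 1-bromo-3-methylbut-2-ene (prenyl bromide)
Product: 4 1,3-dimethoxy-2-(3-methylbut-2-en-1-yl)benzene, via 2,6-dimethoxyphenyllithium 3 (not isolated)
Conditions: n-BuLi, THF, 0 °C to rt; then CuBr·SMe2 (10 mol%), 2, −78 °C to rt
Reagents that add atoms: none
Why: Directed ortho-metalation of 1 takes place at C2 between the two methoxy groups, and the copper-assisted allylic substitution of the aryl anion on prenyl bromide should occur at the primary carbon.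

**Step 2**
Reactants: 4 1,3-dimethoxy-2-(3-methylbut-2-en-1-yl)benzene
Product: 6 3,5-dimethoxy-4-(3-methylbut-2-en-1-yl)phenol, via aryl pinacol boronate 5 (not isolated)
Conditions: [Ir(OMe)(cod)]2 (1.5 mol%), 4,4'-di-tert-butyl-2,2'-bipyridine (3 mol%), B2pin2, THF, 80 °C; then 30% H2O2, aq NaOH, 0 °C
Reagents that add atoms: hydrogen peroxide, OO (phenol oxygen of 6); bis(pinacolato)diboron, CC1(C)OB(OC1(C)C)B1OC(C)(C)C(C)(C)O1 (boryl group of intermediate 5 only)
Why: Sterically controlled iridium-catalysed C–H borylation should select the only ring C–H without an ortho substituent (meta to both methoxy groups, para to the prenyl group), and oxidation of the C–B bond gives the phenol (one-pot Hartwig–Miyaura borylation/oxidation).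

**Step 3**
Reactants: 6 3,5-dimethoxy-4-(3-methylbut-2-en-1-yl)phenol; 7 1-(4-methoxyphenyl)prop-2-en-1-one
Product: 11 (2S)-5,7-dimethoxy-2-(4-methoxyphenyl)-6-(3-methylbut-2-en-1-yl)-3,4-dihydro-2H-chromene, via ketone adduct 8 (not isolated), via lactol 9 (not isolated), via oxocarbenium ion 10 (not isolated)
Conditions: 6 (1.0 equiv), 7 (1.1 equiv), (R)-3,3'-bis(2,4,6-triisopropylphenyl)-BINOL N-triflylphosphoramide (5 mol%), 5 Å molecular sieves, toluene, rt; then Hantzsch ester (diethyl 2,6-dimethyl-1,4-dihydropyridine-3,5-dicarboxylate, 1.3 equiv), −20 °C to rt, same flask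
Reagents that add atoms: none
Why: Proposed new method: the acid activates enone 7 for Friedel–Crafts conjugate addition of the free ortho carbon of phenol 6 (C4–C4a, ketone 8), the phenol oxygen adds to the ketone (O1–C2, lactol 9), ionisation with loss of water gives the 2-anisyl oxocarbenium ion 10 as an ion pair with the chiral phosphoramide anion, and the Hantzsch ester transfers hydride to C2. The closest known reaction types are the acid-catalysed annulation of electron-rich phenols with enones to 2-chromanols and the chiral-phosphate-anion-directed Hantzsch ester reduction of isobenzopyrylium ions; the asymmetric reduction of a 3,4-dihydro-1-benzopyrylium ion formed this way has not been shown. Ring C closes by 6-exo-trig attack of O1 on the C2 carbonyl. The C2 stereocentre is set by the catalyst: the anion holds the cation and the N–H of the Hantzsch ester in one complex and must expose the Re face of C2 to give (S); should the (R)-catalyst expose the Si face, its (S)-enantiomer is used instead. The step needs C- over O-alkylation of the phenol (the two ortho carbons are equivalent and strongly activated by three oxygen substituents, and oxa-Michael addition is reversible) and reduction of the cation but not of enone 7 or the prenyl alkene (the hydride donor is added only after 7 is consumed, and the acid is too weak to protonate an isolated trisubstituted alkene).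

**Compound list**
1 | 1,3-dimethoxybenzene | COc1cccc(OC)c1 | starting material
2 | 1-bromo-3-methylbut-2-ene (prenyl bromide) | CC(C)=CCBr | starting material
3 | 2,6-dimethoxyphenyllithium | [Li]c1c(OC)cccc1OC | intermediate
4 | 1,3-dimethoxy-2-(3-methylbut-2-en-1-yl)benzene | COc1cccc(OC)c1CC=C(C)C | intermediate
5 | 2-[3,5-dimethoxy-4-(3-methylbut-2-en-1-yl)phenyl]-4,4,5,5-tetramethyl-1,3,2-dioxaborolane | COc1cc(B2OC(C)(C)C(C)(C)O2)cc(OC)c1CC=C(C)C | intermediate
6 | 3,5-dimethoxy-4-(3-methylbut-2-en-1-yl)phenol | COc1cc(O)cc(OC)c1CC=C(C)C | intermediate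
7 | 1-(4-methoxyphenyl)prop-2-en-1-one | COc1ccc(C(=O)C=C)cc1 | starting material
8 | 3-[6-hydroxy-2,4-dimethoxy-3-(3-methylbut-2-en-1-yl)phenyl]-1-(4-methoxyphenyl)propan-1-one | COc1ccc(C(=O)CCc2c(O)cc(OC)c(CC=C(C)C)c2OC)cc1 | intermediate
9 | 5,7-dimethoxy-2-(4-methoxyphenyl)-6-(3-methylbut-2-en-1-yl)chroman-2-ol (racemic lactol) | COc1ccc(C2(O)CCc3c(cc(OC)c(CC=C(C)C)c3OC)O2)cc1 | intermediate
10 | 5,7-dimethoxy-2-(4-methoxyphenyl)-6-(3-methylbut-2-en-1-yl)-3,4-dihydro-1-benzopyrylium ion (paired with the chiral phosphoramide anion) | COc1ccc(C2=[O+]c3cc(OC)c(CC=C(C)C)c(OC)c3CC2)cc1 | intermediate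
11 | (2S)-5,7-dimethoxy-2-(4-methoxyphenyl)-6-(3-methylbut-2-en-1-yl)-3,4-dihydro-2H-chromene | COc1ccc([C@@H]2CCc3c(cc(OC)c(CC=C(C)C)c3OC)O2)cc1 | target

**Total step count:** 3
**Longest linear sequence:** 3 (1 → 4 → 6 → 11)

**Steps most likely to fail**

Step 3 (proposed new method). Hydride transfer within the ion pair may show poor facial selectivity, the pyridine by-product may buffer the acid so the reaction stalls at the lactol, or hydride may be diverted to the enone. The fallback uses known chemistry, sets out from 6 and 7 and comes back at 11. The two are joined under an achiral acid (diphenyl phosphate, toluene, 40 °C) and ketone adduct 8 is isolated, in equilibrium with lactol 9. Noyori-type asymmetric transfer hydrogenation with RuCl[(R,R)-TsDPEN](p-cymene) in HCO2H/Et3N should give (1R)-3-[6-hydroxy-2,4-dimethoxy-3-(3-methylbut-2-en-1-yl)phenyl]-1-(4-methoxyphenyl)propan-1-ol F1. Mitsunobu cyclisation (PPh3, DIAD, THF, 0 °C) then closes O1–C2 by phenol attack with inversion at the benzylic carbon, giving 11.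

Step 2. The iridium boryl species or HBpin may hydroborate or migrate the prenyl double bond, or borylation may not stop at one C–H bond. The fallback avoids C–H oxidation in the presence of the alkene by starting with the phenol oxygen in place; it sets out from prenyl bromide 2 and purchased 3,5-dimethoxyphenol F2 and comes back at 6. Silylation (TIPSCl, imidazole, DMF) gives (3,5-dimethoxyphenoxy)triisopropylsilane F3. Lithiation between the two methoxy groups (n-BuLi, THF, 0 °C), away from the bulky silyl ether, gives [2,6-dimethoxy-4-(triisopropylsilyloxy)phenyl]lithium F4. Alkylation with 2 (CuBr·SMe2, −78 °C to rt) gives [3,5-dimethoxy-4-(3-methylbut-2-en-1-yl)phenoxy]triisopropylsilane F5, and TBAF in THF releases 6.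

Step 1. Allylic transposition in the substitution (attack at the tertiary end of the prenyl unit) or halogen–metal exchange with homocoupling may lower the regiochemical purity. The fallback sets out from 1 and comes back at 4. Lithiation to 3 and quenching with allyl bromide, which has no regiochemical ambiguity, gives 2-allyl-1,3-dimethoxybenzene F6. Cross-metathesis with excess 2-methylbut-2-ene (second-generation Grubbs catalyst, CH2Cl2, 40 °C) then installs the trisubstituted alkene of 4.

**Further compounds**
F1 | step 3 | (1R)-3-[6-hydroxy-2,4-dimethoxy-3-(3-methylbut-2-en-1-yl)phenyl]-1-(4-methoxyphenyl)propan-1-ol | COc1ccc([C@H](O)CCc2c(O)cc(OC)c(CC=C(C)C)c2OC)cc1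
F2 | step 2 | 3,5-dimethoxyphenol | COc1cc(O)cc(OC)c1
F3 | step 2 | (3,5-dimethoxyphenoxy)triisopropylsilane | COc1cc(O[Si](C(C)C)(C(C)C)C(C)C)cc(OC)c1
F4 | step 2 | [2,6-dimethoxy-4-(triisopropylsilyloxy)phenyl]lithium | [Li]c1c(OC)cc(O[Si](C(C)C)(C(C)C)C(C)C)cc1OC
F5 | step 2 | [3,5-dimethoxy-4-(3-methylbut-2-en-1-yl)phenoxy]triisopropylsilane | COc1cc(O[Si](C(C)C)(C(C)C)C(C)C)cc(OC)c1CC=C(C)C
F6 | step 1 | 2-allyl-1,3-dimethoxybenzene | COc1cccc(OC)c1CC=C
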